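**Plan**

- Retrosynthesis: the end groups are taken back first (CO2H to CH2OTBS, ArOH to ArOTIPS). The dihydropyran ring is then opened at the aryl C8a–O1 bond (C8a–Cl plus tertiary OH). Last, the C1′–C2 bond between the fully substituted carbinol carbon and the side-chain CH2 is cut, which gives two halves of similar size.
- Enabling feature: C2 of the dihydropyran ring carries O1, a methyl group and two primary CH2 groups (C3 and C1′). Being a carbinol carbon, it can be traced back to a secondary C–H whose ester oxygen first acidifies it and holds lithium and then leaves. C1′ is a primary carbon (a good migrating group on boron), and its nearest alkene, C3′=C4′, is homoallylic and inert.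
- Forward: arene half 7 (four steps from 4-chloro-3,5-dimethylphenol and (R)-propylene oxide) and chain half 15 (six steps from geranyl acetate) are joined at C2 by lithiation–borylation, 1,2-migration and oxidation. The dihydropyran ring is then closed by Pd-catalysed C8a–O1 coupling; the aromatic ring is bought. The chain terminus is oxidised to the acid before the phenol is freed.
- Stereochemistry: C2 comes from (R)-propylene oxide, is inverted once (Mitsunobu) and is transferred stereospecifically in the coupling; its C–O bond is not broken afterwards. Both E alkenes come from the geranyl skeleton and an E-selective allylic oxidation.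

Key step: step 11

Assumption: 4-chloro-3,5-dimethylphenol, (R)-propylene oxide, geranyl acetate and all named reagents are taken as commercial.

**Route**

Step 1
Reactants: 1 4-chloro-3,5-dimethylphenol
Product: 2 (4-chloro-3,5-dimethylphenoxy)triisopropylsilane
Conditions: TIPSCl, imidazole, DMF, rt
Reagents that add atoms: triisopropylsilyl chloride, CC(C)[Si](Cl)(C(C)C)C(C)C
Why: Routine phenol silylation; the bulky, poorly coordinating TIPS ether should survive Grignard, organolithium, peroxide and Pd/carbonate conditions and should disfavour ring metalation ortho to oxygen.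

Step 2
Reactants: 2 (4-chloro-3,5-dimethylphenoxy)triisopropylsilane
Product: 3 [3-(bromomethyl)-4-chloro-5-methylphenoxy]triisopropylsilane
Conditions: NBS (1.0 equiv), AIBN (cat.), PhCF3, 80 °C
Reagents that add atoms: N-bromosuccinimide, O=C1CCC(=O)N1Br
Why: Wohl–Ziegler radical bromination of one of the two equivalent benzylic methyl groups; one equivalent of NBS in a non-polar solvent keeps the reaction on the radical-chain path, and the para chlorine lowers ring nucleophilicity.

Step 3
Reactants: 3 [3-(bromomethyl)-4-chloro-5-methylphenoxy]triisopropylsilane; 4 (R)-propylene oxide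
Product: 6 (2R)-4-[2-chloro-3-methyl-5-(triisopropylsilyloxy)phenyl]butan-2-ol, via benzylic Grignard reagent 5 (not isolated)
Conditions: Mg, Et2O, 0 °C (slow addition of 3); then 4, CuI (10 mol %), THF, −30 → 0 °C; aq NH4Cl
Reagents that add atoms: none
Why: Copper-catalysed SN2 opening of the terminal epoxide by the benzylic Grignard reagent at the unsubstituted CH2 leaves the stereocenter of (R)-propylene oxide untouched and so should give the (R)-carbinol; the aryl chloride is inert to magnesium under conditions that insert into the benzylic C–Br bond.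

Step 4
Reactants: 6 (2R)-4-[2-chloro-3-methyl-5-(triisopropylsilyloxy)phenyl]butan-2-ol
Product: 7 (2S)-4-[2-chloro-3-methyl-5-(triisopropylsilyloxy)phenyl]butan-2-yl 2,4,6-triisopropylbenzoate
Conditions: 2,4,6-triisopropylbenzoic acid, PPh3, DIAD, THF, 0 °C → rt
Reagents that add atoms: 2,4,6-triisopropylbenzoic acid, CC(C)c1cc(C(C)C)c(C(=O)O)c(C(C)C)c1
Why: Mitsunobu esterification proceeds by SN2 displacement of the alkoxyphosphonium ion by the hindered but sufficiently acidic carboxylate, so the (R)-alcohol should give the (S)-benzoate with inversion.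

Step 5
Reactants: 8 geranyl acetate
Product: 9 (2E,6E)-8-hydroxy-3,7-dimethylocta-2,6-dien-1-yl acetate
Conditions: SeO2 (cat.), t-BuOOH, salicylic acid (cat.), CH2Cl2, rt
Reagents that add atoms: tert-butyl hydroperoxide (terminal oxidant, source of the oxygen), CC(C)(C)OO; selenium dioxide (oxygen-transfer catalyst), O=[Se]=O
Why: Riley-type allylic oxidation (ene reaction then [2,3]-shift) attacks the electron-rich 6,7-alkene rather than the acetate-deactivated 2,3-alkene and oxidises the (E)-methyl group, which fixes the E geometry of the future acid terminus.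

Step 6
Reactants: 9 (2E,6E)-8-hydroxy-3,7-dimethylocta-2,6-dien-1-yl acetate
Product: 10 (2E,6E)-8-[(tert-butyldimethylsilyl)oxy]-3,7-dimethylocta-2,6-dien-1-yl acetate
Conditions: TBSCl, imidazole, DMF, rt
Reagents that add atoms: tert-butyldimethylsilyl chloride, CC(C)(C)[Si](C)(C)Cl
Why: Routine silylation of a primary allylic alcohol; the TBS ether is stable to alkoxide, organolithium, peroxide and Pd and can later be removed with mild acid while the aryl TIPS ether stays.

Step 7
Reactants: 10 (2E,6E)-8-[(tert-butyldimethylsilyl)oxy]-3,7-dimethylocta-2,6-dien-1-yl acetate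
Product: 11 (2E,6E)-8-[(tert-butyldimethylsilyl)oxy]-3,7-dimethylocta-2,6-dien-1-ol
Conditions: K2CO3 (cat.), MeOH, rt
Reagents that add atoms: none
Why: Zemplén-type transesterification removes the acetate without touching the silyl ether or the alkene geometry.

Step 8
Reactants: 11 (2E,6E)-8-[(tert-butyldimethylsilyl)oxy]-3,7-dimethylocta-2,6-dien-1-ol
Product: 12 tert-butyl{[(2E,6E)-8-bromo-2,6-dimethylocta-2,6-dien-1-yl]oxy}dimethylsilane
Conditions: CBr4, PPh3, CH2Cl2, 0 °C
Reagents that add atoms: carbon tetrabromide, BrC(Br)(Br)Br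
Why: Appel bromination displaces the alkoxyphosphonium ion by bromide under neutral conditions, which should convert the primary allylic alcohol without allylic transposition or E/Z isomerisation.

Step 9
Reactants: 12 tert-butyl{[(2E,6E)-8-bromo-2,6-dimethylocta-2,6-dien-1-yl]oxy}dimethylsilane
Product: 13 2-[(3E,7E)-9-[(tert-butyldimethylsilyl)oxy]-4,8-dimethylnona-3,7-dien-1-yl]-4,4,5,5-tetramethyl-1,3,2-dioxaborolane
Conditions: CH2(Bpin)2, NaOt-Bu, THF, 0 °C → rt
Reagents that add atoms: bis(4,4,5,5-tetramethyl-1,3,2-dioxaborolan-2-yl)methane, CC1(C)OB(CB2OC(C)(C)C(C)(C)O2)OC1(C)C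
Why: Alkoxide-promoted deborylative alkylation: tert-butoxide adds to one boron of the geminal bis(boronate) and releases an α-boryl carbanion, which displaces the primary allylic bromide by SN2 (the γ-carbon is fully substituted, so SN2′ is disfavoured) and leaves the alkene geometry intact.

Step 10
Reactants: 13 2-[(3E,7E)-9-[(tert-butyldimethylsilyl)oxy]-4,8-dimethylnona-3,7-dien-1-yl]-4,4,5,5-tetramethyl-1,3,2-dioxaborolane
Product: 15 2-[(3E,7E)-9-[(tert-butyldimethylsilyl)oxy]-4,8-dimethylnona-3,7-dien-1-yl]-5,5-dimethyl-1,3,2-dioxaborinane, via boronic acid 14 (not isolated)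
Conditions: NaIO4, NH4OAc, acetone/H2O, rt; then neopentyl glycol, MgSO4, CH2Cl2, rt
Reagents that add atoms: neopentyl glycol, OCC(C)(C)CO
Why: Periodate cleaves the pinacol set free in the hydrolysis equilibrium and so drives the ester to the boronic acid, which condenses with neopentyl glycol to the less hindered six-membered boronate that a hindered tertiary alkyllithium can still borylate.

Step 11
Reactants: 7 (2S)-4-[2-chloro-3-methyl-5-(triisopropylsilyloxy)phenyl]butan-2-yl 2,4,6-triisopropylbenzoate; 15 2-[(3E,7E)-9-[(tert-butyldimethylsilyl)oxy]-4,8-dimethylnona-3,7-dien-1-yl]-5,5-dimethyl-1,3,2-dioxaborinane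
Product: 19 (3R,6E,10E)-12-[(tert-butyldimethylsilyl)oxy]-1-[2-chloro-3-methyl-5-(triisopropylsilyloxy)phenyl]-3,7,11-trimethyldodeca-6,10-dien-3-ol, via lithiated benzoate 16 (not isolated), via boron ate complex 17 (not isolated), via tertiary boronic ester 18 (not isolated)
Conditions: 7 (1.3 equiv), s-BuLi (1.25 equiv), TMEDA, CPME, −60 °C; then 15 (1.0 equiv), −60 °C → rt, then 50 °C; then 30% H2O2, 2 M aq NaOH, THF, 0 °C → rt
Reagents that add atoms: hydrogen peroxide, OO
Why: s-BuLi/TMEDA removes the carbinol proton of 7 (acidified and directed by the triisopropylbenzoate carbonyl) with retention to give the configurationally stable α-oxy alkyllithium 16, which boronate 15 captures with retention as ate complex 17. On warming, the primary C1′ alkyl group migrates from boron to C2 antiperiplanar to the departing triisopropylbenzoate (stereoinvertive 1,2-metallate rearrangement); this forms the C1′–C2 bond in tertiary boronic ester 18, which alkaline peroxide oxidises with retention to 19. The closest known reaction type is the lithiation–borylation of enantioenriched secondary dialkyl 2,4,6-triisopropylbenzoates with primary alkyl neopentyl glycol boronates, a Matteson-type homologation. No ring is closed, and the one new stereocenter, C2, is controlled only by the carbinol configuration of 7: the sequence retention, retention, inversion, retention should turn (S)-7 into (R)-19. The step needs C–H lithiation α to oxygen in preference to attack on the arene or ester; this is secured by the fully substituted benzoate ring, by both positions ortho to chlorine being substituted (no aryne path, slow Cl/Li exchange), by the bulky non-directing OTIPS group and by the low temperature. It also needs migration of carbon rather than the diol oxygen, which the primary migrating group and the good benzoate leaving group favour, while the homoallylic alkene and the silyl ether of 15 are inert to the short exposure to organolithium.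

Step 12
Reactants: 19 (3R,6E,10E)-12-[(tert-butyldimethylsilyl)oxy]-1-[2-chloro-3-methyl-5-(triisopropylsilyloxy)phenyl]-3,7,11-trimethyldodeca-6,10-dien-3-ol
Product: 20 tert-butyl({(2E,6E)-9-[(2R)-2,8-dimethyl-6-(triisopropylsilyloxy)chroman-2-yl]-2,6-dimethylnona-2,6-dien-1-yl}oxy)dimethylsilane
Conditions: Pd(OAc)2 (5 mol %), 2-(di-tert-butylphosphino)-1,1′-binaphthyl (or t-BuXPhos), Cs2CO3, toluene, 90 °C
Reagents that add atoms: none
Why: Intramolecular Buchwald–Hartwig-type etherification: oxidative addition into the C8a–Cl bond, binding of the tertiary alkoxide (which has no hydrogen on the carbinol carbon, so β-hydride reduction of the arene is excluded) and C–O reductive elimination from a seven-membered palladacycle should close the six-membered dihydropyran ring without touching the C2–O bond or its configuration.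

Step 13
Reactants: 20 tert-butyl({(2E,6E)-9-[(2R)-2,8-dimethyl-6-(triisopropylsilyloxy)chroman-2-yl]-2,6-dimethylnona-2,6-dien-1-yl}oxy)dimethylsilane
Product: 21 (2E,6E)-9-[(2R)-2,8-dimethyl-6-(triisopropylsilyloxy)chroman-2-yl]-2,6-dimethylnona-2,6-dien-1-ol
Conditions: PPTS, MeOH, rt
Reagents that add atoms: none
Why: Acid-catalysed methanolysis cleaves the primary alkyl TBS ether much faster than the hindered aryl TIPS ether, which is labile to fluoride and base but not to mild acid.

Step 14
Reactants: 21 (2E,6E)-9-[(2R)-2,8-dimethyl-6-(triisopropylsilyloxy)chroman-2-yl]-2,6-dimethylnona-2,6-dien-1-ol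
Product: 22 (2E,6E)-9-[(2R)-2,8-dimethyl-6-(triisopropylsilyloxy)chroman-2-yl]-2,6-dimethylnona-2,6-dienal
Conditions: MnO2, CH2Cl2, rt
Reagents that add atoms: none
Why: Activated MnO2 oxidises only the allylic alcohol and should keep the E geometry, and the silyl-protected chromanol is not oxidised.

Step 15
Reactants: 22 (2E,6E)-9-[(2R)-2,8-dimethyl-6-(triisopropylsilyloxy)chroman-2-yl]-2,6-dimethylnona-2,6-dienal
Product: 23 (2E,6E)-9-[(2R)-2,8-dimethyl-6-(triisopropylsilyloxy)chroman-2-yl]-2,6-dimethylnona-2,6-dienoic acid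
Conditions: NaClO2, NaH2PO4, 2-methyl-2-butene, t-BuOH/H2O, 0 °C → rt
Reagents that add atoms: sodium chlorite, [Na+].[O-]Cl=O
Why: Pinnick oxidation converts the enal into the α,β-unsaturated acid without isomerisation, and the alkene scavenger traps hypochlorous acid before it can attack the trisubstituted alkenes or the electron-rich arene.

Step 16
Reactants: 23 (2E,6E)-9-[(2R)-2,8-dimethyl-6-(triisopropylsilyloxy)chroman-2-yl]-2,6-dimethylnona-2,6-dienoic acid
Product: 24 (2E,6E)-9-[(2R)-6-hydroxy-2,8-dimethylchroman-2-yl]-2,6-dimethylnona-2,6-dienoic acid (target)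
Conditions: TBAF, AcOH, THF, 0 °C, under argon
Reagents that add atoms: none
Why: Fluoride cleaves the aryl silyl ether, and the acetic acid buffer keeps the oxidation-sensitive 6-hydroxychroman protonated.

**Compound list**

1 | 4-chloro-3,5-dimethylphenol | Cc1cc(O)cc(C)c1Cl | starting material
2 | (4-chloro-3,5-dimethylphenoxy)triisopropylsilane | Cc1cc(O[Si](C(C)C)(C(C)C)C(C)C)cc(C)c1Cl | intermediate
3 | [3-(bromomethyl)-4-chloro-5-methylphenoxy]triisopropylsilane | Cc1cc(O[Si](C(C)C)(C(C)C)C(C)C)cc(CBr)c1Cl | intermediate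
4 | (R)-propylene oxide | C[C@@H]1CO1 | starting material
5 | {[2-chloro-3-methyl-5-(triisopropylsilyloxy)phenyl]methyl}magnesium bromide | Cc1cc(O[Si](C(C)C)(C(C)C)C(C)C)cc(C[Mg]Br)c1Cl | intermediate (not isolated)
6 | (2R)-4-[2-chloro-3-methyl-5-(triisopropylsilyloxy)phenyl]butan-2-ol | C[C@@H](O)CCc1cc(O[Si](C(C)C)(C(C)C)C(C)C)cc(C)c1Cl | intermediate
7 | (2S)-4-[2-chloro-3-methyl-5-(triisopropylsilyloxy)phenyl]butan-2-yl 2,4,6-triisopropylbenzoate | C[C@H](OC(=O)c1c(C(C)C)cc(C(C)C)cc1C(C)C)CCc1cc(O[Si](C(C)C)(C(C)C)C(C)C)cc(C)c1Cl | intermediate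
8 | geranyl acetate, (2E)-3,7-dimethylocta-2,6-dien-1-yl acetate | C/C(=C\COC(C)=O)CCC=C(C)C | starting material
9 | (2E,6E)-8-hydroxy-3,7-dimethylocta-2,6-dien-1-yl acetate | C/C(=C\COC(C)=O)CC/C=C(\C)CO | intermediate
10 | (2E,6E)-8-[(tert-butyldimethylsilyl)oxy]-3,7-dimethylocta-2,6-dien-1-yl acetate | C/C(=C\COC(C)=O)CC/C=C(\C)CO[Si](C)(C)C(C)(C)C | intermediate
11 | (2E,6E)-8-[(tert-butyldimethylsilyl)oxy]-3,7-dimethylocta-2,6-dien-1-ol | C/C(=C\CO)CC/C=C(\C)CO[Si](C)(C)C(C)(C)C | intermediate
12 | tert-butyl{[(2E,6E)-8-bromo-2,6-dimethylocta-2,6-dien-1-yl]oxy}dimethylsilane | C/C(=C\CBr)CC/C=C(\C)CO[Si](C)(C)C(C)(C)C | intermediate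
13 | 2-[(3E,7E)-9-[(tert-butyldimethylsilyl)oxy]-4,8-dimethylnona-3,7-dien-1-yl]-4,4,5,5-tetramethyl-1,3,2-dioxaborolane | C/C(=C\CCB1OC(C)(C)C(C)(C)O1)CC/C=C(\C)CO[Si](C)(C)C(C)(C)C | intermediate
14 | [(3E,7E)-9-[(tert-butyldimethylsilyl)oxy]-4,8-dimethylnona-3,7-dien-1-yl]boronic acid | C/C(=C\CCB(O)O)CC/C=C(\C)CO[Si](C)(C)C(C)(C)C | intermediate (not isolated)
15 | 2-[(3E,7E)-9-[(tert-butyldimethylsilyl)oxy]-4,8-dimethylnona-3,7-dien-1-yl]-5,5-dimethyl-1,3,2-dioxaborinane | C/C(=C\CCB1OCC(C)(C)CO1)CC/C=C(\C)CO[Si](C)(C)C(C)(C)C | intermediate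
16 | (2S)-4-[2-chloro-3-methyl-5-(triisopropylsilyloxy)phenyl]-2-lithiobutan-2-yl 2,4,6-triisopropylbenzoate (Li in place of the carbinol H, retention) | C[C@]([Li])(OC(=O)c1c(C(C)C)cc(C(C)C)cc1C(C)C)CCc1cc(O[Si](C(C)C)(C(C)C)C(C)C)cc(C)c1Cl | intermediate (not isolated)
17 | lithium boronate (ate) complex of 16 and 15: boron bound to C2 of the benzoate (retention), to C1′ of the chain and to the neopentyl glycolate | [Li+].C/C(=C\CC[B-]1(OCC(C)(C)CO1)[C@@](C)(OC(=O)c1c(C(C)C)cc(C(C)C)cc1C(C)C)CCc1cc(O[Si](C(C)C)(C(C)C)C(C)C)cc(C)c1Cl)CC/C=C(\C)CO[Si](C)(C)C(C)(C)C | intermediate (not isolated)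
18 | 2-[(3S,6E,10E)-12-[(tert-butyldimethylsilyl)oxy]-1-[2-chloro-3-methyl-5-(triisopropylsilyloxy)phenyl]-3,7,11-trimethyldodeca-6,10-dien-3-yl]-5,5-dimethyl-1,3,2-dioxaborinane | C/C(=C\CC[C@](B1OCC(C)(C)CO1)(C)CCc1cc(O[Si](C(C)C)(C(C)C)C(C)C)cc(C)c1Cl)CC/C=C(\C)CO[Si](C)(C)C(C)(C)C | intermediate (not isolated)
19 | (3R,6E,10E)-12-[(tert-butyldimethylsilyl)oxy]-1-[2-chloro-3-methyl-5-(triisopropylsilyloxy)phenyl]-3,7,11-trimethyldodeca-6,10-dien-3-ol | C/C(=C\CC[C@](O)(C)CCc1cc(O[Si](C(C)C)(C(C)C)C(C)C)cc(C)c1Cl)CC/C=C(\C)CO[Si](C)(C)C(C)(C)C | intermediate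
20 | tert-butyl({(2E,6E)-9-[(2R)-2,8-dimethyl-6-(triisopropylsilyloxy)chroman-2-yl]-2,6-dimethylnona-2,6-dien-1-yl}oxy)dimethylsilane | C/C(=C\CC[C@]1(C)CCc2cc(O[Si](C(C)C)(C(C)C)C(C)C)cc(C)c2O1)CC/C=C(\C)CO[Si](C)(C)C(C)(C)C | intermediate
21 | (2E,6E)-9-[(2R)-2,8-dimethyl-6-(triisopropylsilyloxy)chroman-2-yl]-2,6-dimethylnona-2,6-dien-1-ol | C/C(=C\CC[C@]1(C)CCc2cc(O[Si](C(C)C)(C(C)C)C(C)C)cc(C)c2O1)CC/C=C(\C)CO | intermediate
22 | (2E,6E)-9-[(2R)-2,8-dimethyl-6-(triisopropylsilyloxy)chroman-2-yl]-2,6-dimethylnona-2,6-dienal | C/C(=C\CC[C@]1(C)CCc2cc(O[Si](C(C)C)(C(C)C)C(C)C)cc(C)c2O1)CC/C=C(\C)C=O | intermediate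
23 | (2E,6E)-9-[(2R)-2,8-dimethyl-6-(triisopropylsilyloxy)chroman-2-yl]-2,6-dimethylnona-2,6-dienoic acid | C/C(=C\CC[C@]1(C)CCc2cc(O[Si](C(C)C)(C(C)C)C(C)C)cc(C)c2O1)CC/C=C(\C)C(=O)O | intermediate
24 | (2E,6E)-9-[(2R)-6-hydroxy-2,8-dimethylchroman-2-yl]-2,6-dimethylnona-2,6-dienoic acid | C/C(=C\CC[C@]1(C)CCc2cc(O)cc(C)c2O1)CC/C=C(\C)C(=O)O | target

**Step count and risks**

Total steps: 16. Longest linear sequence: 12 steps (steps 5–16, from geranyl acetate); the arene branch (steps 1–4) joins at step 11.

Steps most likely to fail: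

Step 11. The base may metalate 7 elsewhere (benzylic positions, the ring, or the C–Cl bond), lithiation of the hindered secondary C–H may stay incomplete, or ate-complex formation and the 1,2-shift between two hindered partners may be slower than decay of the carbenoid. The fallback forms the same C1′–C2 bond by carbonyl addition; it sets out from 6 and 15 and returns at 19. Alcohol 6 would be oxidised with Dess–Martin periodinane to 4-[2-chloro-3-methyl-5-(triisopropylsilyloxy)phenyl]butan-2-one F1. Boronate 15 would be oxidised (NaOH, H2O2) to (3E,7E)-9-[(tert-butyldimethylsilyl)oxy]-4,8-dimethylnona-3,7-dien-1-ol F2, converted with I2, PPh3 and imidazole into tert-butyl{[(2E,6E)-9-iodo-2,6-dimethylnona-2,6-dien-1-yl]oxy}dimethylsilane F3, and this by iodine–zinc exchange (Et2Zn, cat. CuI) into bis[(3E,7E)-9-[(tert-butyldimethylsilyl)oxy]-4,8-dimethylnona-3,7-dien-1-yl]zinc F4. Titanium-catalysed enantioselective 1,2-addition of F4 to F1 [Ti(Oi-Pr)4, a trans-1,2-diaminocyclohexane bis(hydroxycamphorsulfonamide) ligand of the enantiomer that delivers the alkyl group to the face leading to (R), toluene, rt] should give 19 directly. Because the catalyst must tell CH3 from CH2CH2Ar, a lower enantiomeric purity is expected than from the stereospecific route, and enrichment on a chiral stationary phase at 19 or 20 would be planned.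

Step 12. Oxidative addition of Pd(0) into the di-ortho-substituted, electron-rich C–Cl bond may be too slow, with catalyst decay or hydrodechlorination taking over. The fallback uses the chlorine as a nucleofuge in an oxidative dearomatisation instead of a cross-coupling; it sets out from 19 and returns at 21. Excess TBAF would remove both silyl groups to give 4-chloro-3-[(3R,6E,10E)-3,12-dihydroxy-3,7,11-trimethyldodeca-6,10-dien-1-yl]-5-methylphenol F5. Oxidation with PhI(OAc)2 in aqueous MeCN (ipso attack at the para carbon and loss of chloride) should give 2-[(3R,6E,10E)-3,12-dihydroxy-3,7,11-trimethyldodeca-6,10-dien-1-yl]-6-methyl-1,4-benzoquinone F6. With HC(OMe)3, MeOH and cat. PPTS the tertiary hydroxyl should add to the neighbouring quinone carbonyl to give the cyclic ketal (2R)-2-[(3E,7E)-9-hydroxy-4,8-dimethylnona-3,7-dien-1-yl]-8a-methoxy-2,8-dimethyl-2,3,4,8a-tetrahydro-6H-chromen-6-one F7 (mixture at C8a), so that the ring oxygen bond is made at the aryl carbon and the C2–O bond stays intact. Reduction of this quinone monoketal (ascorbic acid, aqueous MeOH) should give (2E,6E)-9-[(2R)-6-hydroxy-2,8-dimethylchroman-2-yl]-2,6-dimethylnona-2,6-dien-1-ol F8. Phenoxide-selective silylation (TIPSCl, DBU, CH2Cl2, 0 °C) would then give 21.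

Step 3. Wurtz-type homocoupling during formation of the benzylic Grignard reagent, or halohydrin formation from the epoxide by magnesium halide, may consume the material. The fallback builds the carbinol by enolate-type alkylation and sets the stereocenter by catalysis; it sets out from 3 and returns at 6. Bromide 3 would alkylate lithiated acetone N,N-dimethylhydrazone (LDA, THF, −78 °C) to give 4-[2-chloro-3-methyl-5-(triisopropylsilyloxy)phenyl]butan-2-one N,N-dimethylhydrazone F9. Mild hydrolysis (aqueous oxalic acid) would give ketone F1, and NaBH4 would give racemic 4-[2-chloro-3-methyl-5-(triisopropylsilyloxy)phenyl]butan-2-ol F10. Dynamic kinetic resolution (ruthenium racemisation catalyst, Candida antarctica lipase B, isopropenyl acetate, toluene) should give (2R)-4-[2-chloro-3-methyl-5-(triisopropylsilyloxy)phenyl]butan-2-yl acetate F11, and DIBAL-H (CH2Cl2, −78 °C) would release 6.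

**Further compounds**

F1 | step 11 | 4-[2-chloro-3-methyl-5-(triisopropylsilyloxy)phenyl]butan-2-one | CC(=O)CCc1cc(O[Si](C(C)C)(C(C)C)C(C)C)cc(C)c1Cl
F2 | step 11 | (3E,7E)-9-[(tert-butyldimethylsilyl)oxy]-4,8-dimethylnona-3,7-dien-1-ol | C/C(=C\CCO)CC/C=C(\C)CO[Si](C)(C)C(C)(C)C
F3 | step 11 | tert-butyl{[(2E,6E)-9-iodo-2,6-dimethylnona-2,6-dien-1-yl]oxy}dimethylsilane | C/C(=C\CCI)CC/C=C(\C)CO[Si](C)(C)C(C)(C)C
F4 | step 11 | bis[(3E,7E)-9-[(tert-butyldimethylsilyl)oxy]-4,8-dimethylnona-3,7-dien-1-yl]zinc | C/C(=C\CC[Zn]CC/C=C(C)/CC/C=C(\C)CO[Si](C)(C)C(C)(C)C)CC/C=C(\C)CO[Si](C)(C)C(C)(C)C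
F5 | step 12 | 4-chloro-3-[(3R,6E,10E)-3,12-dihydroxy-3,7,11-trimethyldodeca-6,10-dien-1-yl]-5-methylphenol | C/C(=C\CC[C@](O)(C)CCc1cc(O)cc(C)c1Cl)CC/C=C(\C)CO
F6 | step 12 | 2-[(3R,6E,10E)-3,12-dihydroxy-3,7,11-trimethyldodeca-6,10-dien-1-yl]-6-methyl-1,4-benzoquinone | C/C(=C\CC[C@](O)(C)CCC1=CC(=O)C=C(C)C1=O)CC/C=C(\C)CO
F7 | step 12 | (2R)-2-[(3E,7E)-9-hydroxy-4,8-dimethylnona-3,7-dien-1-yl]-8a-methoxy-2,8-dimethyl-2,3,4,8a-tetrahydro-6H-chromen-6-one | C/C(=C\CC[C@]1(C)CCC2=CC(=O)C=C(C)C2(OC)O1)CC/C=C(\C)CO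
F8 | step 12 | (2E,6E)-9-[(2R)-6-hydroxy-2,8-dimethylchroman-2-yl]-2,6-dimethylnona-2,6-dien-1-ol | C/C(=C\CC[C@]1(C)CCc2cc(O)cc(C)c2O1)CC/C=C(\C)CO
F9 | step 3 | 4-[2-chloro-3-methyl-5-(triisopropylsilyloxy)phenyl]butan-2-one N,N-dimethylhydrazone | CC(CCc1cc(O[Si](C(C)C)(C(C)C)C(C)C)cc(C)c1Cl)=NN(C)C
F10 | step 3 | racemic 4-[2-chloro-3-methyl-5-(triisopropylsilyloxy)phenyl]butan-2-ol | CC(O)CCc1cc(O[Si](C(C)C)(C(C)C)C(C)C)cc(C)c1Cl
F11 | step 3 | (2R)-4-[2-chloro-3-methyl-5-(triisopropylsilyloxy)phenyl]butan-2-yl acetate | C[C@@H](OC(C)=O)CCc1cc(O[Si](C(C)C)(C(C)C)C(C)C)cc(C)c1Cl
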